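**Strategy.** The depside ester is made first and ring A (the 4-hydroxy-2-methoxy-6-propylbenzoyl ring) is then grown on it. The key step is a Diels–Alder reaction between the 4-O-hex-2-ynoate of benzyl 2,4-dihydroxy-6-propylbenzoate (ring B) and 1,1-dimethoxy-3-(trimethylsilyloxy)buta-1,3-diene, followed by loss of methanol. It forms the C1–C2 and C5–C6 bonds of ring A and delivers C2–OMe (ketene acetal carbon), C4–OH (silyl enol ether carbon) and C6–propyl (alkyne carbon) already differentiated. The hindered 2,6-disubstituted aryl ester is therefore never made by acylation, and no phenol of ring A needs protection. The target has no stereocentre.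

Key step: step 6

Remark: ring A is the acyl ring, numbered from its carbonyl-bearing carbon C1; ring B is the salicylic acid ring.

**Step 1**
Reactants: 1 5-propylbenzene-1,3-diol
Product: 2 2,4-dihydroxy-6-propylbenzoic acid
Conditions: CH3OMgOCO2CH3 (methyl magnesium carbonate, 2 M in DMF), 120 °C, N2; then cold 3 M HCl
Reagents that add atoms: methyl magnesium carbonate, CO[Mg]OC(=O)OC
Why: Kolbe–Schmitt-type carboxylation with methyl magnesium carbonate, in which the magnesium phenoxide is carboxylated ortho to one hydroxyl and para to the other and the product is held as a magnesium salicylate chelate, as known for 5-alkylresorcinols.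

**Step 2**
Reactants: 2 2,4-dihydroxy-6-propylbenzoic acid
Product: 3 benzyl 2,4-dihydroxy-6-propylbenzoate
Conditions: BnBr (1.05 equiv), KHCO3, DMF, rt
Reagents that add atoms: benzyl bromide, BrCc1ccccc1
Why: SN2 O-alkylation of the carboxylate, since hydrogencarbonate deprotonates only the carboxylic acid and leaves both phenols free.

**Step 3**
Reactants: 3 benzyl 2,4-dihydroxy-6-propylbenzoate; 4 hex-2-ynoic acid
Product: 5 benzyl 4-(hex-2-ynoyloxy)-2-hydroxy-6-propylbenzoate
Conditions: DCC, DMAP (5 mol %), CH2Cl2, −10 °C to rt
Reagents that add atoms: none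
Why: Steglich esterification, selective for the 4-OH because the 2-OH is hydrogen-bonded to the benzyl ester carbonyl and flanked by it, with low temperature and little DMAP to suppress amine addition to the ynoate.

**Step 4**
Reactants: 6 1,1-dimethoxyethene; 7 acetyl chloride
Product: 8 4,4-dimethoxybut-3-en-2-one
Conditions: pyridine, Et2O, 0 °C to rt; filtration and distillation without aqueous work-up
Reagents that add atoms: none
Why: C-acylation of a ketene acetal, in which the nucleophilic CH2 terminus attacks the acylpyridinium ion and loss of a proton gives the push–pull β,β-dimethoxy enone.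

**Step 5**
Reactants: 8 4,4-dimethoxybut-3-en-2-one
Product: 9 1,1-dimethoxy-3-(trimethylsilyloxy)buta-1,3-diene
Conditions: TMSOTf, Et3N, Et2O, 0 °C; pentane extraction, distillation, used at once
Reagents that add atoms: trimethylsilyl trifluoromethanesulfonate, C[Si](C)(C)OS(=O)(=O)C(F)(F)F
Why: Soft enolization with O-silylation of a methyl ketone, in which silylation at the carbonyl oxygen gives a dimethoxy-stabilized cation that triethylamine deprotonates at the only α' position (the CH3 group) to give the 2-silyloxydiene.

**Step 6**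
Reactants: 5 benzyl 4-(hex-2-ynoyloxy)-2-hydroxy-6-propylbenzoate; 9 1,1-dimethoxy-3-(trimethylsilyloxy)buta-1,3-diene
Product: 12 benzyl 2-hydroxy-4-[(4-hydroxy-2-methoxy-6-propylbenzoyl)oxy]-6-propylbenzoate, via cyclohexadiene cycloadduct 10 (not isolated), via aryl trimethylsilyl ether 11 (not isolated)
Conditions: 9 (3 equiv), toluene, 110 °C, sealed tube; then 1 M HCl, THF, rt
Reagents that add atoms: none
Why: A (4+2) cycloaddition of an electron-rich 1,1-dialkoxy-3-silyloxybutadiene (a Danishefsky-type diene) to a 2-alkynoate followed by aromatization is the known way to 4-hydroxy-2-methoxy-6-alkylbenzoates, applied here to an aryl ester. Ring A closes in a (4+2) mode, either concerted and asynchronous or by Michael addition and ring closure, and both paths form the same C5–C6 and C1–C2 bonds. Both oxygen donors of the diene raise the HOMO coefficient at its CH2 terminus, which bonds to the propyl-bearing β-carbon of the ynoate, so the C(OMe)2 carbon bonds to the α-carbon and the methoxy group ends up ortho and the silyloxy group para to the ester. Cycloadduct 10 holds a ketal carbon and a ring CH2 in a 1,4-cyclohexadiene and loses methanol with gain of aromaticity to give 11, whose O–Si bond alone is cleaved by dilute acid. No stereocentre is formed. The chelated 2-OH of ring B and the two ester carbonyls are not dienophiles, and the excess of diene covers protonation by that phenol and by the methanol released.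

**Step 7**
Reactants: 12 benzyl 2-hydroxy-4-[(4-hydroxy-2-methoxy-6-propylbenzoyl)oxy]-6-propylbenzoate
Product: 13 2-hydroxy-4-[(4-hydroxy-2-methoxy-6-propylbenzoyl)oxy]-6-propylbenzoic acid
Conditions: H2 (1 atm), 10% Pd/C, EtOAc, rt
Reagents that add atoms: none
Why: Hydrogenolysis of the benzyl ester, under which the aryl ester, the methyl ether and both arenes are inert.

**Compound list**
1 | 5-propylbenzene-1,3-diol | CCCc1cc(O)cc(O)c1 | starting material
2 | 2,4-dihydroxy-6-propylbenzoic acid | CCCc1cc(O)cc(O)c1C(=O)O | intermediate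
3 | benzyl 2,4-dihydroxy-6-propylbenzoate | CCCc1cc(O)cc(O)c1C(=O)OCc1ccccc1 | intermediate
4 | hex-2-ynoic acid | CCCC#CC(=O)O | starting material
5 | benzyl 4-(hex-2-ynoyloxy)-2-hydroxy-6-propylbenzoate | CCCC#CC(=O)Oc1cc(O)c(C(=O)OCc2ccccc2)c(CCC)c1 | intermediate
6 | 1,1-dimethoxyethene | C=C(OC)OC | starting material
7 | acetyl chloride | CC(=O)Cl | starting material
8 | 4,4-dimethoxybut-3-en-2-one | CC(=O)C=C(OC)OC | intermediate
9 | 1,1-dimethoxy-3-(trimethylsilyloxy)buta-1,3-diene | C=C(O[Si](C)(C)C)C=C(OC)OC | intermediate
10 | benzyl 4-{[6,6-dimethoxy-2-propyl-4-(trimethylsilyloxy)cyclohexa-1,4-diene-1-carbonyl]oxy}-2-hydroxy-6-propylbenzoate | CCCC1=C(C(=O)Oc2cc(O)c(C(=O)OCc3ccccc3)c(CCC)c2)C(OC)(OC)C=C(O[Si](C)(C)C)C1 | intermediate (not isolated)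
11 | benzyl 2-hydroxy-4-{[2-methoxy-6-propyl-4-(trimethylsilyloxy)benzoyl]oxy}-6-propylbenzoate | CCCc1cc(O[Si](C)(C)C)cc(OC)c1C(=O)Oc1cc(O)c(C(=O)OCc2ccccc2)c(CCC)c1 | intermediate (not isolated)
12 | benzyl 2-hydroxy-4-[(4-hydroxy-2-methoxy-6-propylbenzoyl)oxy]-6-propylbenzoate | CCCc1cc(O)cc(OC)c1C(=O)Oc1cc(O)c(C(=O)OCc2ccccc2)c(CCC)c1 | intermediate
13 | 2-hydroxy-4-[(4-hydroxy-2-methoxy-6-propylbenzoyl)oxy]-6-propylbenzoic acid | CCCc1cc(OC(=O)c2c(CCC)cc(O)cc2OC)cc(O)c1C(=O)O | target

**Step count and risks**
Total step count: 7. Longest linear sequence: 5 steps (steps 1, 2, 3, 6, 7); the diene branch (steps 4, 5) joins at step 6.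

Steps most likely to fail:

1. Step 6. The cycloaddition of the β-alkyl ynoate may be slower than the loss of the diene, through protonation of the ketene acetal by the chelated phenol or by released methanol, or through thermal decomposition. The fallback gives up the ring construction for a classical depside coupling; it sets out from 3 and comes back at 13. Selective 4-O-benzylation of 3 (BnBr, K2CO3, acetone) should give benzyl 4-(benzyloxy)-2-hydroxy-6-propylbenzoate F1. Methylation of the chelated 2-OH (MeI, K2CO3, DMF, 60 °C) should give benzyl 4-(benzyloxy)-2-methoxy-6-propylbenzoate F2. Saponification of the hindered ester (KOH, DMSO/H2O, 90 °C) should give 4-(benzyloxy)-2-methoxy-6-propylbenzoic acid F3. Coupling with a second portion of 3 by the mixed anhydride method (trifluoroacetic anhydride, toluene, rt) should give benzyl 4-{[4-(benzyloxy)-2-methoxy-6-propylbenzoyl]oxy}-2-hydroxy-6-propylbenzoate F4. Hydrogenolysis (H2, Pd/C, EtOAc) removes both benzyl groups and gives 13.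

2. Step 1. Carboxylation may take place at the carbon between the two hydroxyl groups, or the acid may decarboxylate during acidic work-up. The fallback installs the carboxyl carbon by formylation and oxidation; it sets out from 1 and comes back at 2. Vilsmeier–Haack formylation (POCl3, DMF, 0 °C to rt; aqueous hydrolysis) should give 2,4-dihydroxy-6-propylbenzaldehyde F5. Pinnick oxidation (NaClO2, NaH2PO4, 2-methylbut-2-ene, DMSO/H2O, rt) should then give 2.

3. Step 4. The ketene acetal may oligomerize under the acid set free, and acetyl chloride may be dehydrochlorinated to ketene. The fallback makes the same enone by acylation of a dichloroalkene and substitution; it sets out from 7 and comes back at 8. Addition of 7 to 1,1-dichloroethene (AlCl3, CH2Cl2, 0 °C) should give 4,4,4-trichlorobutan-2-one F6. This loses hydrogen chloride on distillation to give 4,4-dichlorobut-3-en-2-one F7. Double addition–elimination with NaOCH3 (2 equiv, MeOH, 0 °C) should give 8.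

**Further compounds**
F1 | step 6 | benzyl 4-(benzyloxy)-2-hydroxy-6-propylbenzoate | CCCc1cc(OCc2ccccc2)cc(O)c1C(=O)OCc1ccccc1
F2 | step 6 | benzyl 4-(benzyloxy)-2-methoxy-6-propylbenzoate | CCCc1cc(OCc2ccccc2)cc(OC)c1C(=O)OCc1ccccc1
F3 | step 6 | 4-(benzyloxy)-2-methoxy-6-propylbenzoic acid | CCCc1cc(OCc2ccccc2)cc(OC)c1C(=O)O
F4 | step 6 | benzyl 4-{[4-(benzyloxy)-2-methoxy-6-propylbenzoyl]oxy}-2-hydroxy-6-propylbenzoate | CCCc1cc(OCc2ccccc2)cc(OC)c1C(=O)Oc1cc(O)c(C(=O)OCc2ccccc2)c(CCC)c1
F5 | step 1 | 2,4-dihydroxy-6-propylbenzaldehyde | CCCc1cc(O)cc(O)c1C=O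
F6 | step 4 | 4,4,4-trichlorobutan-2-one | CC(=O)CC(Cl)(Cl)Cl
F7 | step 4 | 4,4-dichlorobut-3-en-2-one | CC(=O)C=C(Cl)Cl
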